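Remark on the chemistry (assumption): (R)-2-decyloxirane 1 and acetone N,N-dimethylhydrazone 2 are taken as purchasable; 1 is otherwise one step from the cheap racemate by hydrolytic kinetic resolution, and 2 one step from acetone. Atom numbers (O1, C2, C3, C4, C4a, C5, C6, O7, C8, C8a) are those of the pyrano[3,4-b]pyran core of the target and are used for the corresponding atoms of all intermediates.

## Analysis of the target

The target 13 is (2R,6R)-6-decyl-2-heptyl-2,3,5,6-tetrahydro-4H,8H-pyrano[3,4-b]pyran-4,8-dione. Ring A (C4a, C5, C6, O7, C8, C8a) is an α,β-unsaturated δ-lactone and ring B (O1, C2, C3, C4, C4a, C8a) is a 2,3-dihydro-4H-pyran-4-one; the two rings share the tetrasubstituted C4a=C8a double bond. That double bond is a masked tricarbonyl: C8a is both the enol-ether carbon of the vinylogous ester O1–C8a=C4a–C4=O and the α-carbon of the lactone, so C8–C8a is a 1,2-dioxygenated bond, and C4a is the former α-carbon of a ketone that has a second α-carbon (C3). The two stereocentres, C2 (heptyl) and C6 (decyl), are both R, both secondary C–O carbons, and lie five bonds apart on opposite edges of a flat core, so neither can control the other. The sensitive points are the O1–C2 bond, which sits β to the C4 ketone (a C3 enolate can open ring B by retro-oxa-Michael reaction and erase C2), the lactone, and the C5 hydrogens, whose removal can expel the O7 carboxylate. The feature that decides the strategy is ring B: it is a γ-pyrone ring that has taken up one heptyl group and one hydrogen across C2=C3. In the unsaturated parent, ring B has no stereocentre and C2 is an unsubstituted, electrophilic vinylogous-ester carbon. The difficulties are the regiochemistry of the tricarbonyl assembly (C4a, not C3, must carry C8a), the fully substituted push–pull alkene, and the C2 configuration without a neighbouring stereocentre.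

## Retrosynthetic reasoning

**C2–heptyl bond (key disconnection).** The exocyclic bond between C2 and the heptyl chain is cut, which turns 13 into the flat fused γ-pyrone 10 and the heptyl Grignard reagent 11. The cut is made here because C2 is the only stereocentre of ring B and the unsaturated ring has none. 10 is seven carbons smaller, has a single stereocentre, and needs no enantiopure heptyl-bearing building block. The forward reaction must be a copper-catalysed conjugate addition that dearomatizes ring B, is controlled by the catalyst alone, attacks C2 and not C8a, and holds the enolate as silyl enol ether 12 until it is protonated.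

**Ring B of 10 (O1–C2 and C2–C3).** C2 of the pyranone is a formate-level carbon between the C3 methyl carbon of an acetyl group and the enol oxygen on C8a. Removing it leads to the acetyl enol lactone 7 and the amide acetal 8, through enaminone 9. This is the standard chromone construction and leaves ring A and the whole tricarbonyl core in 7.

**C4a–C8a (ring A).** The bond between the ketone α-carbon and the future C8a is cut, giving the mixed oxalate 6, in which both carbons of the C8–C8a unit hang on the C6 oxygen. The reason for tethering is regiochemical: in 6 the ketone has a methyl and a methylene α-carbon, and only the methylene can reach the oxalate through a six-membered transition state. The forward reaction is an intramolecular Claisen condensation that closes the lactone and creates the C4a=C8a enol in one operation.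

**Ester C–O bond.** 6 is the ester of the γ-hydroxy ketone 4 with the oxalyl half-ester chloride 5; this is a plain acylation.

**C4a–C5 bond region of 4.** The bond between the ketone α-carbon chain and the epoxide-derived methylene is cut, giving epoxide 1 and hydrazone 2 (through hydroxy hydrazone 3). The C6 stereocentre is bought with 1 and is never touched again, because every later bond is formed away from its C–O bond.

## Alternatives that were turned down

Alternative 1: (the textbook route) Cut both ring C–O bonds of the core (O1–C8a and O7–C8) and C4a–C8a, opening 13 to an acyclic 2,4-diketo ester. Forward: the bis-silylated dihydroxy ketone (8R,13R)-8,13-bis(tert-butyldimethylsilyloxy)tricosan-10-one A1 is C-acylated with an oxalic diester under base to the diketo ester A2, and acid then removes both silyl groups and closes rings A and B in one pot. It was turned down for three reasons: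
- A1 has two enolisable methylenes (C9 and C11 of the chain) of similar acidity, and nothing directs an intermolecular acylation to C11.
- The C9 enolate has the C8 silyloxy group in the β-position and can expel it (E1cB), which destroys the future C2 stereocentre.
- A1 needs two separately made enantiopure fragments and protecting groups, so the precursor costs more steps than the whole route below while its key step still forms only one C–C bond.

Alternative 2: Cut O1–C2 and C2–C3 (ring B by hetero-Diels–Alder reaction or Mukaiyama aldol addition and cyclization). Forward: the silyloxy diene A3, reached from 7 by O-methylation and enol silylation, combines with the eight-carbon aldehyde under a chiral Lewis acid, and acid closes ring B with loss of the methoxy group. It was turned down because the diene terminus C8a is fully substituted and carries the C8 carbonyl, so the diene is hindered and captodative and a concerted cycloaddition is not to be expected. The stepwise Mukaiyama pathway with an unbranched aliphatic aldehyde is the weakest case for catalytic enantiocontrol, and two extra protecting and activating operations are needed. It is also the disconnection most chemists would draw for a dihydropyranone; its stoichiometric boron-aldol form is kept only as a fallback.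

Alternative 3: Cut C8–C8a and O7–C8 (union of two electrophilic carbons by carbonylation). Forward: the β-keto-δ-lactone A4 is converted into the ketene-acetal triflate A5, and a palladium-catalysed carbonylative lactonization inserts one carbon between C8a and the C6 hydroxyl and closes ring A. It was turned down for three reasons:
- O-sulfonylation of A4 should occur at the C4 oxygen (the conjugated 2-pyranone-type enol) and not at the lactone oxygen needed for A5, so carbonylation would deliver the isomeric ring fusion.
- A4 itself requires C-alkylation of a cyclic 1,3-dicarbonyl anion with an epoxide, which competes with O-alkylation and furan formation.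
- Two enantiopure building blocks are again required.

Key step: step 5

## Route

Step 1
Reactants: 1 (R)-2-decyloxirane; 2 acetone N,N-dimethylhydrazone
Product: 4 (R)-5-hydroxypentadecan-2-one, via hydroxy hydrazone 3 (not isolated)
Conditions: 2 (1.2 equiv), n-BuLi (1.15 equiv), THF, −78 to 0 °C; then 1, 0 °C to rt; H2O; then sat. aq. oxalic acid, Et2O, rt
Reagents that add atoms: acetone N,N-dimethylhydrazone, CC(C)=NN(C)C; water, O
Why: Corey–Enders hydrazone alkylation: the lithium azaenolate opens the terminal epoxide at its unsubstituted carbon (SN2), so the C–O bond of the stereocentre is not touched and the R configuration of 1 becomes C6 of the target; mild oxalic acid hydrolysis then frees the ketone.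

Step 2
Reactants: 4 (R)-5-hydroxypentadecan-2-one; 5 methyl chlorooxoacetate
Product: 6 methyl (R)-2-oxopentadecan-5-yl oxalate
Conditions: 5 (1.2 equiv), pyridine (2 equiv), CH2Cl2, 0 °C
Reagents that add atoms: methyl chlorooxoacetate, COC(=O)C(Cl)=O
Why: Acylation of a secondary alcohol by an acid chloride; it drains the open hydroxy ketone from its hemiketal equilibrium and places both carbons of the future C8–C8a unit on the C6 oxygen.

Step 3
Reactants: 6 methyl (R)-2-oxopentadecan-5-yl oxalate
Product: 7 (R)-4-acetyl-6-decyl-3-hydroxy-5,6-dihydro-2H-pyran-2-one
Conditions: KOtBu (2.2 equiv), THF (0.02 M), 0 °C to rt; then 1 M aq. HCl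
Reagents that add atoms: none
Why: Intramolecular Claisen (Dieckmann-type) condensation under equilibrating enolate conditions: only the methylene enolate (future C4a) reaches the oxalate through a six-membered transition state (6-exo-trig), the methyl enolate would need an eight-membered one, and the product leaves the equilibrium as its stabilized potassium enolate. Ring A and the C4a–C8a bond are formed and the stereocentre is not involved.

Step 4
Reactants: 7 (R)-4-acetyl-6-decyl-3-hydroxy-5,6-dihydro-2H-pyran-2-one; 8 N,N-dimethylformamide dimethyl acetal
Product: 10 (R)-6-decyl-5,6-dihydro-4H,8H-pyrano[3,4-b]pyran-4,8-dione, via enaminone 9 (not isolated)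
Conditions: 8 (2.5 equiv), PhMe, 80 °C; then AcOH, 80 °C
Reagents that add atoms: N,N-dimethylformamide dimethyl acetal, COC(OC)N(C)C
Why: Amide-acetal condensation at the activated acetyl methyl group gives the enaminone, and acid drives 6-endo addition of the enol oxygen to the β-carbon with loss of dimethylamine (the chromone construction). The close analogy is the conversion of 3-acetyl-4-hydroxy-2-pyranones and 3-acetyl-4-hydroxycoumarins into fused γ-pyrones.

Step 5
Reactants: 10 (R)-6-decyl-5,6-dihydro-4H,8H-pyrano[3,4-b]pyran-4,8-dione; 11 heptylmagnesium bromide
Product: 13 (2R,6R)-6-decyl-2-heptyl-2,3,5,6-tetrahydro-4H,8H-pyrano[3,4-b]pyran-4,8-dione, via silyl enol ether 12 (not isolated)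
Conditions: 11 (1.5 equiv, slow addition), CuBr·SMe2 (5 mol %), (R)-1-[(SP)-2-(dicyclohexylphosphino)ferrocenyl]ethyldiphenylphosphine or its enantiomer (6 mol %), Me3SiCl (2 equiv), CH2Cl2, −78 °C; then 1 M aq. HCl, THF, 0 °C
Reagents that add atoms: heptylmagnesium bromide, CCCCCCC[Mg]Br
Why: Proposed new method: copper-catalysed enantioselective 1,4-addition of an alkyl Grignard reagent to the C2=C3 bond of a lactone-fused, non-benzannulated γ-pyrone; the closest known reaction type is the CuBr·SMe2/ferrocenyl-diphosphine-catalysed conjugate addition of Grignard reagents to chromones, 4-quinolones and N-acyl-4-pyridones, and the reasoning is that 10 offers the same O1–C2H=C3H–C4=O vinylogous ester as a chromone, made more electrophilic by the C8 carbonyl on C8a. Mechanism: transmetalation gives a ligand-bound heptylcopper species (monovalent copper) that forms a π-complex with C2=C3, adds oxidatively at C2 to a trivalent copper σ-complex and reductively eliminates to form the C2–heptyl bond; the magnesium enolate is silylated in the flask to 12, and dilute acid protonates C3 to release the C4 ketone. No ring is closed; ring B is dearomatized. The one new stereocentre, C2, is set by the chiral diphosphine on copper: heptyl has to arrive on the Re face of C2 (priorities O1 > C3 > H) to give 2R, and C6, five bonds away on a flat bicycle, should exert no bias, so the ligand enantiomer is chosen in a pilot pair of runs, the two possible products being diastereomers. Site selectivity is needed for C2 over C8a (also a β-alkoxy-enone carbon), C4a and the two carbonyls: C2 is the only electrophilic carbon that carries hydrogen and sits on a disubstituted alkene, whereas addition at C8a or C4a would have to build a quaternary centre on a tetrasubstituted push–pull alkene, and copper catalysis at −78 °C keeps 1,2-addition at C4 and C8 slow. Trapping as 12 is essential because it blocks retro-oxa-Michael opening of the C3 enolate (the leaving group would be the stabilized O1–C8a enolate), the one pathway that could erase the new C2 configuration.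

## Compound list

1 | (R)-2-decyloxirane [(R)-1,2-epoxydodecane] | CCCCCCCCCC[C@@H]1CO1 | starting material
2 | acetone N,N-dimethylhydrazone | CC(C)=NN(C)C | starting material
3 | (R)-2-(2,2-dimethylhydrazinylidene)pentadecan-5-ol (formed as its lithium alkoxide) | CCCCCCCCCC[C@@H](O)CCC(C)=NN(C)C | intermediate
4 | (R)-5-hydroxypentadecan-2-one | CCCCCCCCCC[C@@H](O)CCC(C)=O | intermediate
5 | methyl chlorooxoacetate | COC(=O)C(Cl)=O | starting material
6 | methyl (R)-2-oxopentadecan-5-yl oxalate | CCCCCCCCCC[C@@H](OC(=O)C(=O)OC)CCC(C)=O | intermediate
7 | (R)-4-acetyl-6-decyl-3-hydroxy-5,6-dihydro-2H-pyran-2-one | CCCCCCCCCC[C@@H]1CC(C(C)=O)=C(O)C(=O)O1 | intermediate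
8 | N,N-dimethylformamide dimethyl acetal | COC(OC)N(C)C | starting material
9 | (R,E)-6-decyl-4-[3-(dimethylamino)prop-2-enoyl]-3-hydroxy-5,6-dihydro-2H-pyran-2-one | CCCCCCCCCC[C@@H]1CC(C(=O)/C=C/N(C)C)=C(O)C(=O)O1 | intermediate
10 | (R)-6-decyl-5,6-dihydro-4H,8H-pyrano[3,4-b]pyran-4,8-dione | CCCCCCCCCC[C@@H]1CC2=C(OC=CC2=O)C(=O)O1 | intermediate
11 | heptylmagnesium bromide | CCCCCCC[Mg]Br | starting material
12 | (2R,6R)-6-decyl-2-heptyl-4-[(trimethylsilyl)oxy]-5,6-dihydro-2H,8H-pyrano[3,4-b]pyran-8-one | CCCCCCCCCC[C@@H]1CC2=C(O[C@H](CCCCCCC)C=C2O[Si](C)(C)C)C(=O)O1 | intermediate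
13 | (2R,6R)-6-decyl-2-heptyl-2,3,5,6-tetrahydro-4H,8H-pyrano[3,4-b]pyran-4,8-dione | CCCCCCCCCC[C@@H]1CC2=C(O[C@H](CCCCCCC)CC2=O)C(=O)O1 | target

## Step count and least certain steps

Total step count: 5. Longest linear sequence: 5 steps (1 to 13).

**Step 5 (key step, proposed new method).**
- What may go wrong: poor facial selectivity at C2, because the catalyst–substrate fit known for benzo-fused pyranones need not carry over to a lactone-fused one.
- Ring opening of the C3 enolate by retro-oxa-Michael reaction before it is silylated, which would scramble C2.
- Deprotonation at C5 by the Grignard reagent with β-elimination of the O7 carboxylate.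
- 1,2-Addition to the lactone carbonyl.
- Fallback (known chemistry only, sets out from 7 and comes back at 13): 7 is O-methylated with Me3SiCHN2 in MeOH/PhMe to the methyl enol ether (R)-4-acetyl-6-decyl-3-methoxy-5,6-dihydro-2H-pyran-2-one F1. The acetyl group of F1 is enolized with Ipc2BCl (the enantiomer that leads to the R carbinol) and Et3N, and the boron enolate is added to octanal (Ipc2BCl-mediated methyl ketone aldol) to give (R)-6-decyl-4-[(R)-3-hydroxydecanoyl]-3-methoxy-5,6-dihydro-2H-pyran-2-one F2. CF3CO2H in CH2Cl2 then closes ring B by 6-endo addition of the new hydroxyl to C8a and loss of methanol, which gives 13 with the carbinol C–O bond intact. Because C6 is fixed, any C2 epimer is a diastereomer and can be removed by chromatography or crystallization.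

**Step 3.**
- What may go wrong: enolization toward the methyl group followed by intermolecular acylation.
- Cleavage of the oxalate tether by alkoxide (transesterification), which sets an untethered oxalate free. Both lead to acylation at the wrong α-carbon.
- Fallback (sets out from 1 and comes back at 10, and so also bypasses step 4): commercial 4,4-dimethoxybutan-2-one is condensed with N,N-dimethylhydrazine to 4,4-dimethoxybutan-2-one N,N-dimethylhydrazone F3. Its lithium azaenolate (LiN(iPr)2, THF, −78 °C, formed at the methyl group) opens 1, and buffered hydrolysis (aq. CuCl2, pH 7) gives (R)-6-hydroxy-1,1-dimethoxyhexadecan-3-one F4. Acylation with 5 and pyridine gives (R)-1,1-dimethoxy-3-oxohexadecan-6-yl methyl oxalate F5. KOtBu (3 equiv, THF) first eliminates methanol from the β-keto acetal, which leaves the future C4a as the only enolisable carbon, and the Claisen ring closure then gives (R)-6-decyl-3-hydroxy-4-[(E)-3-methoxyprop-2-enoyl]-5,6-dihydro-2H-pyran-2-one F6. CF3CO2H closes the pyranone by addition–elimination at the methoxyvinyl carbon and gives 10.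

**Step 1.**
- What may go wrong: during the acidic hydrolysis of the hydrazone, the γ-hydroxy ketone may close to its cyclic hemiketal and lose water to a dihydrofuran, which removes the free hydroxyl needed in step 2.
- Fallback (sets out from 1 and comes back at 6): 1 is opened with 2-methylallylmagnesium chloride and catalytic CuI (THF, −30 °C) to (R)-2-methylpentadec-1-en-5-ol F7. Acylation with 5 and pyridine gives methyl (R)-2-methylpentadec-1-en-5-yl oxalate F8, and ozonolysis (O3, CH2Cl2, −78 °C; then Me2S) of the 1,1-disubstituted alkene gives 6, so the free hydroxy ketone never forms.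

## Further compounds

F1 | step 5 | (R)-4-acetyl-6-decyl-3-methoxy-5,6-dihydro-2H-pyran-2-one | CCCCCCCCCC[C@@H]1CC(C(C)=O)=C(OC)C(=O)O1
F2 | step 5 | (R)-6-decyl-4-[(R)-3-hydroxydecanoyl]-3-methoxy-5,6-dihydro-2H-pyran-2-one | CCCCCCCCCC[C@@H]1CC(C(=O)C[C@H](O)CCCCCCC)=C(OC)C(=O)O1
F3 | step 3 | 4,4-dimethoxybutan-2-one N,N-dimethylhydrazone | COC(CC(C)=NN(C)C)OC
F4 | step 3 | (R)-6-hydroxy-1,1-dimethoxyhexadecan-3-one | CCCCCCCCCC[C@@H](O)CCC(=O)CC(OC)OC
F5 | step 3 | (R)-1,1-dimethoxy-3-oxohexadecan-6-yl methyl oxalate | CCCCCCCCCC[C@@H](OC(=O)C(=O)OC)CCC(=O)CC(OC)OC
F6 | step 3 | (R)-6-decyl-3-hydroxy-4-[(E)-3-methoxyprop-2-enoyl]-5,6-dihydro-2H-pyran-2-one | CCCCCCCCCC[C@@H]1CC(C(=O)/C=C/OC)=C(O)C(=O)O1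
F7 | step 1 | (R)-2-methylpentadec-1-en-5-ol | CCCCCCCCCC[C@@H](O)CCC(C)=C
F8 | step 1 | methyl (R)-2-methylpentadec-1-en-5-yl oxalate | CCCCCCCCCC[C@@H](OC(=O)C(=O)OC)CCC(C)=C
A1 | alternative 1 | (8R,13R)-8,13-bis[(tert-butyldimethylsilyl)oxy]tricosan-10-one | CCCCCCC[C@@H](O[Si](C)(C)C(C)(C)C)CC(=O)CC[C@H](O[Si](C)(C)C(C)(C)C)CCCCCCCCCC
A2 | alternative 1 | methyl (6R)-6-[(tert-butyldimethylsilyl)oxy]-3-{(2R)-2-[(tert-butyldimethylsilyl)oxy]dodecyl}-2,4-dioxotridecanoate | COC(=O)C(=O)C(C[C@H](O[Si](C)(C)C(C)(C)C)CCCCCCCCCC)C(=O)C[C@H](O[Si](C)(C)C(C)(C)C)CCCCCCC
A3 | alternative 2 | (R)-6-decyl-3-methoxy-4-[1-(trimethylsilyloxy)vinyl]-5,6-dihydro-2H-pyran-2-one | CCCCCCCCCC[C@@H]1CC(C(=C)O[Si](C)(C)C)=C(OC)C(=O)O1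
A4 | alternative 3 | (R)-6-heptyl-3-[(R)-2-hydroxydodecyl]dihydro-2H-pyran-2,4(3H)-dione | CCCCCCC[C@@H]1CC(=O)C(C[C@H](O)CCCCCCCCCC)C(=O)O1
A5 | alternative 3 | (R)-6-heptyl-3-[(R)-2-hydroxydodecyl]-4-oxo-5,6-dihydro-4H-pyran-2-yl trifluoromethanesulfonate | CCCCCCC[C@@H]1CC(=O)C(C[C@H](O)CCCCCCCCCC)=C(OS(=O)(=O)C(F)(F)F)O1
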